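**Retrosynthetic overview**
1. The target is the (S)-configured 3-hydroxybutenolide; its only stereocentre is the quaternary ring carbon bearing O, CO2Me, the benzyl group and the aryl-bearing ring carbon.
2. The butenolide (the only ring made, closed last before deprotection) is cut at the lactone C–O and the ring C=C, giving tertiary α-hydroxy-β-keto ester 13 and acetoxyacetyl chloride.
3. Key disconnection: the tertiary C–O bond of 13, made by enantioselective hydroxylation of the α-benzyl aroylacetate 11; this sets the stereocentre.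
4. 11 comes from a twofold Stille prenylation of dibromide 9, which comes from reductive Knoevenagel benzylation of β-keto ester 5 with aldehyde 7; 5 comes from Roskamp homologation of aldehyde 3.
5. Phenols travel as TBS ethers (no acid, no hydrogenation, no electrophilic oxidant near prenyl or catechol) and are freed in one buffered fluoride step.

Assumption: the SMILES is read as (S) at the quaternary lactone carbon (priorities O > CO2Me > ring C > CH2); the hydroxylation catalyst is used as whichever antipode gives (S)-13, to be established in a first run.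

**Step 1**
Reactants: 1 3-bromo-4,5-dihydroxybenzaldehyde; 2 tert-butyldimethylsilyl chloride
Product: 3 3-bromo-4,5-bis(tert-butyldimethylsilyloxy)benzaldehyde
Conditions: 2 (2.5 equiv), imidazole (5 equiv), DMF, rt
Reagents that add atoms: tert-butyldimethylsilyl chloride, CC(C)(C)[Si](C)(C)Cl
Why: Imidazole-promoted silyl ether formation caps both catechol hydroxyls so that the later tin, base and peroxide steps never meet a free catechol; no stereocentre is involved.

**Step 2**
Reactants: 3 3-bromo-4,5-bis(tert-butyldimethylsilyloxy)benzaldehyde; 4 methyl diazoacetate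
Product: 5 methyl 3-[3-bromo-4,5-bis(tert-butyldimethylsilyloxy)phenyl]-3-oxopropanoate
Conditions: 4 (1.3 equiv), SnCl2 (10 mol %), CH2Cl2, rt
Reagents that add atoms: methyl diazoacetate, COC(=O)C=[N+]=[N-]
Why: Roskamp homologation: the tin-activated aldehyde adds the diazo ester and a 1,2-hydride shift with loss of N2 gives the β-keto ester in one step, with no stereocentre formed.

**Step 3**
Reactants: 6 3-bromo-4-hydroxybenzaldehyde; 2 tert-butyldimethylsilyl chloride
Product: 7 3-bromo-4-(tert-butyldimethylsilyloxy)benzaldehyde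
Conditions: 2 (1.2 equiv), imidazole (2.5 equiv), DMF, rt
Reagents that add atoms: tert-butyldimethylsilyl chloride, CC(C)(C)[Si](C)(C)Cl
Why: The same silylation protects the phenol of ring A so that only the tertiary alcohol is acylated in step 7; no stereocentre is involved.

**Step 4**
Reactants: 5 methyl 3-[3-bromo-4,5-bis(tert-butyldimethylsilyloxy)phenyl]-3-oxopropanoate; 7 3-bromo-4-(tert-butyldimethylsilyloxy)benzaldehyde
Product: 9 methyl 2-[3-bromo-4-(tert-butyldimethylsilyloxy)benzyl]-3-[3-bromo-4,5-bis(tert-butyldimethylsilyloxy)phenyl]-3-oxopropanoate (racemic), via benzylidene keto ester 8 (not isolated)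
Conditions: piperidinium acetate (10 mol %), Hantzsch ester (diethyl 2,6-dimethyl-1,4-dihydropyridine-3,5-dicarboxylate, 1.2 equiv), toluene, 60 °C
Reagents that add atoms: none
Why: Knoevenagel condensation gives the electron-poor benzylidene keto ester, which is reduced in the same flask by transfer hydrogenation from the Hantzsch ester (reductive Knoevenagel alkylation), so the benzyl group is attached without dialkylation and the new centre is racemic and later erased by enolisation.

**Step 5**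
Reactants: 9 methyl 2-[3-bromo-4-(tert-butyldimethylsilyloxy)benzyl]-3-[3-bromo-4,5-bis(tert-butyldimethylsilyloxy)phenyl]-3-oxopropanoate (racemic); 10 tributyl(3-methylbut-2-en-1-yl)stannane
Product: 11 methyl 2-[4-(tert-butyldimethylsilyloxy)-3-(3-methylbut-2-en-1-yl)benzyl]-3-[3,4-bis(tert-butyldimethylsilyloxy)-5-(3-methylbut-2-en-1-yl)phenyl]-3-oxopropanoate (racemic)
Conditions: 10 (2.6 equiv), Pd(PPh3)4 (10 mol %), DMF, 100 °C
Reagents that add atoms: tributyl(3-methylbut-2-en-1-yl)stannane, CCCC[Sn](CCCC)(CCCC)CC=C(C)C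
Why: Twofold Stille coupling: zerovalent palladium inserts into each aryl bromide and the stannane transfers its tin-bearing CH2 carbon, giving linear prenyl groups under neutral conditions that leave the silyl ethers and keto ester untouched; the racemic centre is not affected.

**Step 6**
Reactants: 11 methyl 2-[4-(tert-butyldimethylsilyloxy)-3-(3-methylbut-2-en-1-yl)benzyl]-3-[3,4-bis(tert-butyldimethylsilyloxy)-5-(3-methylbut-2-en-1-yl)phenyl]-3-oxopropanoate (racemic); 12 cumene hydroperoxide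
Product: 13 methyl (2S)-2-hydroxy-2-[4-(tert-butyldimethylsilyloxy)-3-(3-methylbut-2-en-1-yl)benzyl]-3-[3,4-bis(tert-butyldimethylsilyloxy)-5-(3-methylbut-2-en-1-yl)phenyl]-3-oxopropanoate
Conditions: 12 (1.5 equiv), tert-leucine-derived bifunctional iminophosphorane–thiourea organocatalyst (10 mol %, the antipode giving the S alcohol), toluene, −30 °C
Reagents that add atoms: cumene hydroperoxide, CC(C)(OO)c1ccccc1
Why: Proposed new method: the superbasic iminophosphorane (far more basic than a cinchona amine) deprotonates the weakly acidic acyclic α-benzyl aroylacetate, the thiourea arm holds the planar enolate as a chiral hydrogen-bonded ion pair while the iminophosphoranium N–H binds the hydroperoxide, and the enolate carbon attacks the terminal peroxide oxygen from the exposed face (SN2 at oxygen, cumyloxide leaving and being reprotonated), so the tertiary C–O bond and the (S) stereocentre are created together from the racemic enolisable substrate; the closest known reaction is the cinchona-amine-catalysed α-hydroxylation of cyclic β-keto esters with cumene hydroperoxide, which has not been shown for acyclic α-benzyl aroylacetates or with this catalyst class.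

**Step 7**
Reactants: 13 methyl (2S)-2-hydroxy-2-[4-(tert-butyldimethylsilyloxy)-3-(3-methylbut-2-en-1-yl)benzyl]-3-[3,4-bis(tert-butyldimethylsilyloxy)-5-(3-methylbut-2-en-1-yl)phenyl]-3-oxopropanoate; 14 acetoxyacetyl chloride
Product: 15 methyl (2S)-2-(2-acetoxyacetoxy)-2-[4-(tert-butyldimethylsilyloxy)-3-(3-methylbut-2-en-1-yl)benzyl]-3-[3,4-bis(tert-butyldimethylsilyloxy)-5-(3-methylbut-2-en-1-yl)phenyl]-3-oxopropanoate
Conditions: 14 (2 equiv), pyridine (4 equiv), DMAP (20 mol %), CH2Cl2, 0 °C to rt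
Reagents that add atoms: acetoxyacetyl chloride, CC(=O)OCC(=O)Cl
Why: DMAP-catalysed esterification of the hindered tertiary alcohol by a small, reactive acid chloride; the stereocentre has no hydrogen and is retained, and capping the hydroxyl blocks any α-ketol rearrangement.

**Step 8**
Reactants: 15 methyl (2S)-2-(2-acetoxyacetoxy)-2-[4-(tert-butyldimethylsilyloxy)-3-(3-methylbut-2-en-1-yl)benzyl]-3-[3,4-bis(tert-butyldimethylsilyloxy)-5-(3-methylbut-2-en-1-yl)phenyl]-3-oxopropanoate
Product: 18 methyl (2S)-3-[3,4-bis(tert-butyldimethylsilyloxy)-5-(3-methylbut-2-en-1-yl)phenyl]-2-[4-(tert-butyldimethylsilyloxy)-3-(3-methylbut-2-en-1-yl)benzyl]-4-hydroxy-5-oxo-2,5-dihydrofuran-2-carboxylate, via aldol lactone 16 (not isolated), via acetyl-shifted lactone 17 (not isolated)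
Conditions: DBU (3 equiv), dry MeCN, 0 °C to rt; aqueous citric acid work-up
Reagents that add atoms: none
Why: Base-mediated intramolecular aldol condensation of an α-(acetoxyacetoxy) aryl ketone, a known route to 3-oxygenated 4-aryl-5,5-disubstituted furanones: DBU enolises the acetoxyacetate CH2, 5-exo aldol closure gives 16, the acetyl group shifts to the new tertiary alkoxide to give 17, and E1cB loss of acetate delivers the stabilised 3-hydroxybutenolide while the hydrogen-free quaternary stereocentre is untouched.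

**Step 9**
Reactants: 18 methyl (2S)-3-[3,4-bis(tert-butyldimethylsilyloxy)-5-(3-methylbut-2-en-1-yl)phenyl]-2-[4-(tert-butyldimethylsilyloxy)-3-(3-methylbut-2-en-1-yl)benzyl]-4-hydroxy-5-oxo-2,5-dihydrofuran-2-carboxylate
Product: 19 methyl (2S)-3-[3,4-dihydroxy-5-(3-methylbut-2-en-1-yl)phenyl]-4-hydroxy-2-[4-hydroxy-3-(3-methylbut-2-en-1-yl)benzyl]-5-oxo-2,5-dihydrofuran-2-carboxylate
Conditions: TBAF (3.5 equiv), AcOH (4 equiv), THF, 0 °C
Reagents that add atoms: none
Why: Fluoride-mediated silyl ether cleavage buffered by acetic acid frees the three phenols without base-induced catechol oxidation or lactone opening and without any acid that could cyclise an ortho-prenylphenol to a chroman; the stereocentre is untouched.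

**Compound list**
1 | 3-bromo-4,5-dihydroxybenzaldehyde | O=Cc1cc(O)c(O)c(Br)c1 | starting material
2 | tert-butyldimethylsilyl chloride | CC(C)(C)[Si](C)(C)Cl | starting material
3 | 3-bromo-4,5-bis(tert-butyldimethylsilyloxy)benzaldehyde | O=Cc1cc(O[Si](C)(C)C(C)(C)C)c(O[Si](C)(C)C(C)(C)C)c(Br)c1 | intermediate
4 | methyl diazoacetate | COC(=O)C=[N+]=[N-] | starting material
5 | methyl 3-[3-bromo-4,5-bis(tert-butyldimethylsilyloxy)phenyl]-3-oxopropanoate | COC(=O)CC(=O)c1cc(O[Si](C)(C)C(C)(C)C)c(O[Si](C)(C)C(C)(C)C)c(Br)c1 | intermediate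
6 | 3-bromo-4-hydroxybenzaldehyde | O=Cc1ccc(O)c(Br)c1 | starting material
7 | 3-bromo-4-(tert-butyldimethylsilyloxy)benzaldehyde | O=Cc1ccc(O[Si](C)(C)C(C)(C)C)c(Br)c1 | intermediate
8 | methyl 2-[3-bromo-4,5-bis(tert-butyldimethylsilyloxy)benzoyl]-3-[3-bromo-4-(tert-butyldimethylsilyloxy)phenyl]prop-2-enoate (E/Z mixture) | COC(=O)C(=Cc1ccc(O[Si](C)(C)C(C)(C)C)c(Br)c1)C(=O)c1cc(O[Si](C)(C)C(C)(C)C)c(O[Si](C)(C)C(C)(C)C)c(Br)c1 | intermediate (not isolated)
9 | methyl 2-[3-bromo-4-(tert-butyldimethylsilyloxy)benzyl]-3-[3-bromo-4,5-bis(tert-butyldimethylsilyloxy)phenyl]-3-oxopropanoate (racemic) | COC(=O)C(Cc1ccc(O[Si](C)(C)C(C)(C)C)c(Br)c1)C(=O)c1cc(O[Si](C)(C)C(C)(C)C)c(O[Si](C)(C)C(C)(C)C)c(Br)c1 | intermediate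
10 | tributyl(3-methylbut-2-en-1-yl)stannane | CCCC[Sn](CCCC)(CCCC)CC=C(C)C | starting material
11 | methyl 2-[4-(tert-butyldimethylsilyloxy)-3-(3-methylbut-2-en-1-yl)benzyl]-3-[3,4-bis(tert-butyldimethylsilyloxy)-5-(3-methylbut-2-en-1-yl)phenyl]-3-oxopropanoate (racemic) | COC(=O)C(Cc1ccc(O[Si](C)(C)C(C)(C)C)c(CC=C(C)C)c1)C(=O)c1cc(O[Si](C)(C)C(C)(C)C)c(O[Si](C)(C)C(C)(C)C)c(CC=C(C)C)c1 | intermediate
12 | cumene hydroperoxide | CC(C)(OO)c1ccccc1 | starting material
13 | methyl (2S)-2-hydroxy-2-[4-(tert-butyldimethylsilyloxy)-3-(3-methylbut-2-en-1-yl)benzyl]-3-[3,4-bis(tert-butyldimethylsilyloxy)-5-(3-methylbut-2-en-1-yl)phenyl]-3-oxopropanoate | COC(=O)[C@@](C(=O)c1cc(O[Si](C)(C)C(C)(C)C)c(O[Si](C)(C)C(C)(C)C)c(CC=C(C)C)c1)(Cc1ccc(O[Si](C)(C)C(C)(C)C)c(CC=C(C)C)c1)O | intermediate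
14 | acetoxyacetyl chloride | CC(=O)OCC(=O)Cl | starting material
15 | methyl (2S)-2-(2-acetoxyacetoxy)-2-[4-(tert-butyldimethylsilyloxy)-3-(3-methylbut-2-en-1-yl)benzyl]-3-[3,4-bis(tert-butyldimethylsilyloxy)-5-(3-methylbut-2-en-1-yl)phenyl]-3-oxopropanoate | COC(=O)[C@@](C(=O)c1cc(O[Si](C)(C)C(C)(C)C)c(O[Si](C)(C)C(C)(C)C)c(CC=C(C)C)c1)(Cc1ccc(O[Si](C)(C)C(C)(C)C)c(CC=C(C)C)c1)OC(=O)COC(C)=O | intermediate
16 | methyl (2S)-4-acetoxy-3-[3,4-bis(tert-butyldimethylsilyloxy)-5-(3-methylbut-2-en-1-yl)phenyl]-2-[4-(tert-butyldimethylsilyloxy)-3-(3-methylbut-2-en-1-yl)benzyl]-3-hydroxy-5-oxooxolane-2-carboxylate (mixture at ring positions 3 and 4) | COC(=O)[C@@]1(Cc2ccc(O[Si](C)(C)C(C)(C)C)c(CC=C(C)C)c2)OC(=O)C(OC(C)=O)C1(O)c1cc(O[Si](C)(C)C(C)(C)C)c(O[Si](C)(C)C(C)(C)C)c(CC=C(C)C)c1 | intermediate (not isolated)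
17 | methyl (2S)-3-acetoxy-3-[3,4-bis(tert-butyldimethylsilyloxy)-5-(3-methylbut-2-en-1-yl)phenyl]-2-[4-(tert-butyldimethylsilyloxy)-3-(3-methylbut-2-en-1-yl)benzyl]-4-hydroxy-5-oxooxolane-2-carboxylate (mixture at ring positions 3 and 4) | COC(=O)[C@@]1(Cc2ccc(O[Si](C)(C)C(C)(C)C)c(CC=C(C)C)c2)OC(=O)C(O)C1(OC(C)=O)c1cc(O[Si](C)(C)C(C)(C)C)c(O[Si](C)(C)C(C)(C)C)c(CC=C(C)C)c1 | intermediate (not isolated)
18 | methyl (2S)-3-[3,4-bis(tert-butyldimethylsilyloxy)-5-(3-methylbut-2-en-1-yl)phenyl]-2-[4-(tert-butyldimethylsilyloxy)-3-(3-methylbut-2-en-1-yl)benzyl]-4-hydroxy-5-oxo-2,5-dihydrofuran-2-carboxylate | COC(=O)[C@@]1(Cc2ccc(O[Si](C)(C)C(C)(C)C)c(CC=C(C)C)c2)OC(=O)C(O)=C1c1cc(O[Si](C)(C)C(C)(C)C)c(O[Si](C)(C)C(C)(C)C)c(CC=C(C)C)c1 | intermediate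
19 | methyl (2S)-3-[3,4-dihydroxy-5-(3-methylbut-2-en-1-yl)phenyl]-4-hydroxy-2-[4-hydroxy-3-(3-methylbut-2-en-1-yl)benzyl]-5-oxo-2,5-dihydrofuran-2-carboxylate | COC(=O)[C@@]1(Cc2ccc(O)c(CC=C(C)C)c2)OC(=O)C(O)=C1c1cc(O)c(O)c(CC=C(C)C)c1 | target

**Step count and risks**
Total step count: 9. Longest linear sequence: 8 steps (steps 1, 2, 4, 5, 6, 7, 8, 9 from compound 1); step 3 is the only side branch.

The step most likely to fail is the hydroxylation of 11 to 13 (step 6), because it is new. An acyclic enolate may give low enantioselectivity, the hydroperoxide may degrade the iminophosphorane, and the alkoxide by-product could trigger retro-Claisen cleavage. If the enantiomeric excess falls short, 13 is polished by one recrystallisation or a chiral SFC pass. The fallback uses known chemistry and sets out from 11. The potassium enolate (KN(SiMe3)2, THF, −78 °C) is quenched with racemic 2-(phenylsulfonyl)-3-phenyloxaziridine (Davis enolate hydroxylation, which leaves the prenyl groups alone at this temperature) to give racemic methyl 2-hydroxy-2-[4-(tert-butyldimethylsilyloxy)-3-(3-methylbut-2-en-1-yl)benzyl]-3-[3,4-bis(tert-butyldimethylsilyloxy)-5-(3-methylbut-2-en-1-yl)phenyl]-3-oxopropanoate F1. Preparative chiral SFC then separates the unwanted (2R)-hydroxy keto ester F2 from the (S)-enantiomer, and the route is rejoined at 13.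

The second is the ring closure of 15 to 18 (step 8). The acetoxyacetate enolate could instead attack the neighbouring methyl ester (Dieckmann closure to a tetronic acid), and the intermediate aldolate could fragment at the bond to the quaternary carbon, which would also erode the stereocentre. The fallback sets out from 13 and replaces the aldol by an olefination that is selective for ketones and irreversible. Alcohol 13 is esterified (DCC, DMAP, CH2Cl2) with 2-(tert-butyldimethylsilyloxy)-2-(dimethoxyphosphoryl)acetic acid F3, obtained from its methyl ester with LiOH, to give the silyloxy phosphonoacetate ester F4. An intramolecular Horner–Wadsworth–Emmons reaction (LiCl, DBU, MeCN) then closes the ring to the fully silylated butenolide F5. The buffered fluoride conditions of step 9 remove all four silyl groups, and the route is rejoined at 19.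

The third is the twofold Stille coupling on 9 (step 5). Two hindered, electron-rich ortho-silyloxy aryl bromides must both couple, with linear regiochemistry, in the presence of an enolisable keto ester that could protodestannylate the reagent. The fallback sets out from 3 and 7 and installs each prenyl group before the halves are joined, as a single coupling on a simple aldehyde-activated aryl bromide. From 3, Stille coupling with 10 gives 3,4-bis(tert-butyldimethylsilyloxy)-5-(3-methylbut-2-en-1-yl)benzaldehyde F6, and Roskamp homologation with 4 gives methyl 3-[3,4-bis(tert-butyldimethylsilyloxy)-5-(3-methylbut-2-en-1-yl)phenyl]-3-oxopropanoate F7. From 7, Stille coupling with 10 gives 4-(tert-butyldimethylsilyloxy)-3-(3-methylbut-2-en-1-yl)benzaldehyde F8. Reductive Knoevenagel alkylation of F7 with F8 under the step 4 conditions passes through the prenylated benzylidene keto ester F9, and the route is rejoined at 11.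

**Further compounds**
F1 | step 6 | methyl 2-hydroxy-2-[4-(tert-butyldimethylsilyloxy)-3-(3-methylbut-2-en-1-yl)benzyl]-3-[3,4-bis(tert-butyldimethylsilyloxy)-5-(3-methylbut-2-en-1-yl)phenyl]-3-oxopropanoate (racemic) | COC(=O)C(O)(Cc1ccc(O[Si](C)(C)C(C)(C)C)c(CC=C(C)C)c1)C(=O)c1cc(O[Si](C)(C)C(C)(C)C)c(O[Si](C)(C)C(C)(C)C)c(CC=C(C)C)c1
F2 | step 6 | methyl (2R)-2-hydroxy-2-[4-(tert-butyldimethylsilyloxy)-3-(3-methylbut-2-en-1-yl)benzyl]-3-[3,4-bis(tert-butyldimethylsilyloxy)-5-(3-methylbut-2-en-1-yl)phenyl]-3-oxopropanoate | COC(=O)[C@](C(=O)c1cc(O[Si](C)(C)C(C)(C)C)c(O[Si](C)(C)C(C)(C)C)c(CC=C(C)C)c1)(Cc1ccc(O[Si](C)(C)C(C)(C)C)c(CC=C(C)C)c1)O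
F3 | step 8 | 2-(tert-butyldimethylsilyloxy)-2-(dimethoxyphosphoryl)acetic acid (racemic) | COP(=O)(OC)C(O[Si](C)(C)C(C)(C)C)C(=O)O
F4 | step 8 | methyl (2S)-2-{[2-(tert-butyldimethylsilyloxy)-2-(dimethoxyphosphoryl)acetyl]oxy}-2-[4-(tert-butyldimethylsilyloxy)-3-(3-methylbut-2-en-1-yl)benzyl]-3-[3,4-bis(tert-butyldimethylsilyloxy)-5-(3-methylbut-2-en-1-yl)phenyl]-3-oxopropanoate (epimers at the phosphonate carbon) | COC(=O)[C@@](C(=O)c1cc(O[Si](C)(C)C(C)(C)C)c(O[Si](C)(C)C(C)(C)C)c(CC=C(C)C)c1)(Cc1ccc(O[Si](C)(C)C(C)(C)C)c(CC=C(C)C)c1)OC(=O)C(O[Si](C)(C)C(C)(C)C)P(=O)(OC)OC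
F5 | step 8 | methyl (2S)-3-[3,4-bis(tert-butyldimethylsilyloxy)-5-(3-methylbut-2-en-1-yl)phenyl]-2-[4-(tert-butyldimethylsilyloxy)-3-(3-methylbut-2-en-1-yl)benzyl]-4-(tert-butyldimethylsilyloxy)-5-oxo-2,5-dihydrofuran-2-carboxylate | COC(=O)[C@@]1(Cc2ccc(O[Si](C)(C)C(C)(C)C)c(CC=C(C)C)c2)OC(=O)C(O[Si](C)(C)C(C)(C)C)=C1c1cc(O[Si](C)(C)C(C)(C)C)c(O[Si](C)(C)C(C)(C)C)c(CC=C(C)C)c1
F6 | step 5 | 3,4-bis(tert-butyldimethylsilyloxy)-5-(3-methylbut-2-en-1-yl)benzaldehyde | O=Cc1cc(O[Si](C)(C)C(C)(C)C)c(O[Si](C)(C)C(C)(C)C)c(CC=C(C)C)c1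
F7 | step 5 | methyl 3-[3,4-bis(tert-butyldimethylsilyloxy)-5-(3-methylbut-2-en-1-yl)phenyl]-3-oxopropanoate | COC(=O)CC(=O)c1cc(O[Si](C)(C)C(C)(C)C)c(O[Si](C)(C)C(C)(C)C)c(CC=C(C)C)c1
F8 | step 5 | 4-(tert-butyldimethylsilyloxy)-3-(3-methylbut-2-en-1-yl)benzaldehyde | O=Cc1ccc(O[Si](C)(C)C(C)(C)C)c(CC=C(C)C)c1
F9 | step 5 | methyl 2-[3,4-bis(tert-butyldimethylsilyloxy)-5-(3-methylbut-2-en-1-yl)benzoyl]-3-[4-(tert-butyldimethylsilyloxy)-3-(3-methylbut-2-en-1-yl)phenyl]prop-2-enoate (E/Z mixture, not isolated) | COC(=O)C(=Cc1ccc(O[Si](C)(C)C(C)(C)C)c(CC=C(C)C)c1)C(=O)c1cc(O[Si](C)(C)C(C)(C)C)c(O[Si](C)(C)C(C)(C)C)c(CC=C(C)C)c1
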